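The plan rests on forming the central ring B last. Ring B carries an aroyloxy group at C4 (the ester to ring A), a carboxyl carbon at C1 (the ester to the ring C oxygen), a hydroxyl at C2 and a methyl at C6. This pattern maps onto a 1,1,3-trioxygenated butadiene and a but-2-ynoate. A Diels–Alder benzannulation joins a ketene acetal diene that already holds the ring A ester on its C3 oxygen to the but-2-ynoate ester of benzyl orsellinate. It forms C1–C2 and C5–C6 of ring B, and elimination of methanol then delivers the arene. Both depside links are thus made on simple partners before the union.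

Key step: step 7

Assumption: the double-bond geometries drawn for enol ester 6 (E) and for the ketene acetal of diene 7 (Z) are the expected ones but are of no consequence, since these carbons end up in the diene and in the arene; adduct 13 is racemic at its ketal carbon, which is lost on aromatisation.

Step 1
Reactants: 1 3,4,5-trimethoxytoluene
Product: 2 2,3,4-trimethoxy-6-methylbenzaldehyde
Conditions: POCl3, DMF, 0→80 °C; then ice-water
Reagents that add atoms: N,N-dimethylformamide CN(C)C=O; water O
Why: Vilsmeier–Haack formylation, in which the chloroiminium ion attacks one of the two symmetry-equivalent free ring positions of 1, each activated by an ortho and a para methoxy group, so a single aldehyde should form.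

Step 2
Reactants: 2 2,3,4-trimethoxy-6-methylbenzaldehyde
Product: 3 2,3,4-trimethoxy-6-methylbenzoic acid
Conditions: NaClO2, NaH2PO4, 2-methyl-2-butene, t-BuOH/H2O, rt
Reagents that add atoms: sodium chlorite [Na+].[O-]Cl=O
Why: Pinnick oxidation converts the hindered aldehyde into the acid under buffered conditions, and the alkene scavenger should consume hypochlorous acid before it can chlorinate the electron-rich ring.

Step 3
Reactants: 3 2,3,4-trimethoxy-6-methylbenzoic acid; 4 methyl acetoacetate
Product: 6 methyl (E)-3-[(2,3,4-trimethoxy-6-methylbenzoyl)oxy]but-2-enoate, via acid chloride 5 (not isolated)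
Conditions: (COCl)2, cat. DMF, CH2Cl2, 0 °C→rt, evaporate; then 4, Et3N, CH2Cl2, 0 °C→rt
Reagents that add atoms: none
Why: Acid chloride formation followed by enolate O-acylation (enol ester formation), in which the non-chelated triethylammonium enolate of the β-keto ester and a hard, hindered aroyl chloride should react through oxygen and give mainly the E enol ester.

Step 4
Reactants: 6 methyl (E)-3-[(2,3,4-trimethoxy-6-methylbenzoyl)oxy]but-2-enoate
Product: 7 (Z)-4-methoxy-4-(trimethylsiloxy)buta-1,3-dien-2-yl 2,3,4-trimethoxy-6-methylbenzoate
Conditions: LiN(i-Pr)2 (LDA, commercial solution) premixed with TMSCl, THF, −78 °C; pentane, filtration, used crude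
Reagents that add atoms: chlorotrimethylsilane C[Si](C)(C)Cl
Why: Vinylogous silyl ketene acetal formation (γ-deprotonation and O-silylation of a 3-oxygenated crotonate), in which the two ortho substituents shield the aroyl carbonyl from the bulky amide and the in situ silyl quench keeps the lifetime of the dienolate short.

Step 5
Reactants: 8 orsellinic acid (2,4-dihydroxy-6-methylbenzoic acid)
Product: 9 benzyl 2,4-dihydroxy-6-methylbenzoate (benzyl orsellinate)
Conditions: BnBr, KHCO3, DMF, rt
Reagents that add atoms: benzyl bromide BrCc1ccccc1
Why: Carboxylate O-alkylation (SN2), since bicarbonate deprotonates only the carboxylic acid, so both phenols should stay free, and the mild base at room temperature avoids decarboxylation.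

Step 6
Reactants: 9 benzyl 2,4-dihydroxy-6-methylbenzoate; 10 but-2-ynoic acid
Product: 11 benzyl 4-(but-2-ynoyloxy)-2-hydroxy-6-methylbenzoate
Conditions: DCC, DMAP (5 mol%), CH2Cl2, 0 °C→rt
Reagents that add atoms: none
Why: Steglich esterification, in which the 2-hydroxyl is hydrogen-bonded to and flanked by the benzyl ester, so only the free 4-hydroxyl should be acylated, as in standard depside couplings.

Step 7
Reactants: 7 (Z)-4-methoxy-4-(trimethylsiloxy)buta-1,3-dien-2-yl 2,3,4-trimethoxy-6-methylbenzoate; 11 benzyl 4-(but-2-ynoyloxy)-2-hydroxy-6-methylbenzoate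
Product: 14 benzyl 2-hydroxy-4-({2-hydroxy-6-methyl-4-[(2,3,4-trimethoxy-6-methylbenzoyl)oxy]benzoyl}oxy)-6-methylbenzoate, via silyl ether 12 (not isolated), via cyclohexadiene adduct 13 (not isolated)
Conditions: 11, N,O-bis(trimethylsilyl)acetamide (BSA), toluene, 60 °C, evaporate; then 7 (2 equiv), toluene, 110 °C, sealed tube; then 1 M HCl, THF, rt
Reagents that add atoms: none
Why: Diels–Alder reaction of a 1-alkoxy-1-siloxybuta-1,3-diene with an acetylenic ester followed by aromatisation, the established way from ketene acetal dienes and ynoates to 2-hydroxybenzoates; the chelated phenol of 11 is capped beforehand as silyl ether 12 because a free phenol would protonate the ketene acetal. The normal-electron-demand [4+2] addition (asynchronous, at its polar limit a Mukaiyama–Michael addition followed by closure onto the oxocarbenium carbon) closes the six-membered ring B as an intermolecular annulation of a four-carbon and a two-carbon unit and gives the 1,4-cyclohexadiene 13. The orientation needed, diene C4 (the CH2 terminus) to the methyl-bearing β-carbon of the ynoate and the ketal carbon to the α-carbon, is secured by matched polarity: the donor oxygens at diene C1 and C3 both raise the coefficient at C4 and the ester places the largest LUMO coefficient on the alkyne β-carbon, so the hydroxyl should end up ortho and the aroyloxy group para to the ring B carboxyl. The ketal carbon of 13 is a transient racemic stereocentre that vanishes on aromatisation, so no stereocontrol is required. Dilute acid then removes methanol from the mixed ketal (the more basic methoxy oxygen leaves, the silylated oxygen stays as the phenol) and cleaves both silyl ethers, while the aryl esters, the benzyl ester and the methyl ethers are inert to these conditions.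

Step 8
Reactants: 14 benzyl 2-hydroxy-4-({2-hydroxy-6-methyl-4-[(2,3,4-trimethoxy-6-methylbenzoyl)oxy]benzoyl}oxy)-6-methylbenzoate
Product: 15 2-hydroxy-4-({2-hydroxy-6-methyl-4-[(2,3,4-trimethoxy-6-methylbenzoyl)oxy]benzoyl}oxy)-6-methylbenzoic acid
Conditions: H2 (1 atm), 10% Pd/C, EtOAc, rt
Reagents that add atoms: none
Why: Catalytic hydrogenolysis of the benzyl ester frees the ring C acid under neutral conditions that should leave both aryl ester links, the methyl ethers and the phenols untouched, as in standard depside endgames.

Compound list
1 | 3,4,5-trimethoxytoluene | COc1cc(C)cc(OC)c1OC | starting material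
2 | 2,3,4-trimethoxy-6-methylbenzaldehyde | COc1cc(C)c(C=O)c(OC)c1OC | intermediate
3 | 2,3,4-trimethoxy-6-methylbenzoic acid | COc1cc(C)c(C(=O)O)c(OC)c1OC | intermediate
4 | methyl acetoacetate | CC(=O)CC(=O)OC | starting material
5 | 2,3,4-trimethoxy-6-methylbenzoyl chloride | COc1cc(C)c(C(=O)Cl)c(OC)c1OC | intermediate
6 | methyl (E)-3-[(2,3,4-trimethoxy-6-methylbenzoyl)oxy]but-2-enoate | C/C(=C\C(=O)OC)OC(=O)c1c(C)cc(OC)c(OC)c1OC | intermediate
7 | (Z)-4-methoxy-4-(trimethylsiloxy)buta-1,3-dien-2-yl 2,3,4-trimethoxy-6-methylbenzoate | C=C(OC(=O)c1c(C)cc(OC)c(OC)c1OC)/C=C(/OC)O[Si](C)(C)C | intermediate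
8 | orsellinic acid (2,4-dihydroxy-6-methylbenzoic acid) | Cc1cc(O)cc(O)c1C(=O)O | starting material
9 | benzyl 2,4-dihydroxy-6-methylbenzoate | Cc1cc(O)cc(O)c1C(=O)OCc1ccccc1 | intermediate
10 | but-2-ynoic acid | CC#CC(=O)O | starting material
11 | benzyl 4-(but-2-ynoyloxy)-2-hydroxy-6-methylbenzoate | CC#CC(=O)Oc1cc(C)c(C(=O)OCc2ccccc2)c(O)c1 | intermediate
12 | benzyl 4-(but-2-ynoyloxy)-6-methyl-2-(trimethylsiloxy)benzoate | CC#CC(=O)Oc1cc(C)c(C(=O)OCc2ccccc2)c(O[Si](C)(C)C)c1 | intermediate
13 | racemic cyclohexa-1,4-diene adduct: ring carbon 1 bears the carboxyl esterified by the ring C oxygen, carbon 2 bears methoxy and trimethylsiloxy, carbon 4 the ring A aroyloxy group, carbon 5 is CH2, carbon 6 bears methyl; ring C still carries its trimethylsilyl ether and benzyl ester | COC1(O[Si](C)(C)C)C=C(OC(=O)c2c(C)cc(OC)c(OC)c2OC)CC(C)=C1C(=O)Oc1cc(C)c(C(=O)OCc2ccccc2)c(O[Si](C)(C)C)c1 | intermediate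
14 | benzyl 2-hydroxy-4-({2-hydroxy-6-methyl-4-[(2,3,4-trimethoxy-6-methylbenzoyl)oxy]benzoyl}oxy)-6-methylbenzoate | COc1cc(C)c(C(=O)Oc2cc(C)c(C(=O)Oc3cc(C)c(C(=O)OCc4ccccc4)c(O)c3)c(O)c2)c(OC)c1OC | intermediate
15 | 2-hydroxy-4-({2-hydroxy-6-methyl-4-[(2,3,4-trimethoxy-6-methylbenzoyl)oxy]benzoyl}oxy)-6-methylbenzoic acid | COc1cc(C)c(C(=O)Oc2cc(C)c(C(=O)Oc3cc(C)c(C(=O)O)c(O)c3)c(O)c2)c(OC)c1OC | target

Total step count: 8. Longest linear sequence: 6 steps (steps 1, 2, 3, 4, 7, 8).

Steps most likely to fail

1. Step 7. The aroyloxy group is a weaker donor than the siloxy or alkoxy groups of the dienes normally used, so cycloaddition to the β-methyl ynoate may be slower than thermal decay of the ketene acetal. A stepwise course could erode the orientation. The non-aromatic adduct could also lose its aroyl group before it aromatises. The fallback drops the ring construction and assembles the depside stepwise; it sets out from acid 3 and benzyl ester 9 and returns at 14. Acid 3 and 9 are condensed with trifluoroacetic anhydride in toluene, which acylates the free 4-hydroxyl through the mixed anhydride and gives benzyl 2-hydroxy-6-methyl-4-[(2,3,4-trimethoxy-6-methylbenzoyl)oxy]benzoate F1. Hydrogenolysis (H2, Pd/C, EtOAc) gives 2-hydroxy-6-methyl-4-[(2,3,4-trimethoxy-6-methylbenzoyl)oxy]benzoic acid F2. Coupling of F2 with a second portion of 9 (DCC, toluene) at its non-chelated 4-hydroxyl gives 14.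

2. Step 4. The lithium dienolate may expel the aroyloxy group by β-elimination to an allenoate, or the amide may attack the enol ester, so that the ring A acyl group is lost before silylation.

3. Step 3. The ambident enolate may be acylated on carbon, the hindered acid chloride may react sluggishly, and the enol ester may undergo oxygen-to-carbon acyl migration under amine catalysis.

Further compounds
F1 | step 7 | benzyl 2-hydroxy-6-methyl-4-[(2,3,4-trimethoxy-6-methylbenzoyl)oxy]benzoate | COc1cc(C)c(C(=O)Oc2cc(C)c(C(=O)OCc3ccccc3)c(O)c2)c(OC)c1OC
F2 | step 7 | 2-hydroxy-6-methyl-4-[(2,3,4-trimethoxy-6-methylbenzoyl)oxy]benzoic acid | COc1cc(C)c(C(=O)Oc2cc(C)c(C(=O)O)c(O)c2)c(OC)c1OC
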